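Ring C is cut across O1–C2 and C4–C4a, so that the target falls apart into a ring-A phenol and a p-coumaroyl three-carbon unit. The route exploits the fact that O1 and C4a are ortho neighbours on ring A and that C8, the other ortho carbon, carries the prenyl group. A cinnamoyl group parked on O1 as an aryl ester is moved by a photo-Fries 1,3-shift onto C4a, and the liberated O1 then adds to the enone β-carbon (C2) in the same pot. One operation thus turns an acyclic aryl ester into the complete 8-prenylflavanone core. Kinetic resolution, chelation-guided C5 demethylation and an equatorial hydride delivery then set (2S,4R).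

Key step: step 3

Remark: the target SMILES is read as (2S,4R), that is the 2,4-trans flavan-4-ol with equatorial 2-aryl and axial 4-hydroxyl; the three starting materials are taken as commercially available.

Step 1
Reactants: 1 3,5-dimethoxyphenol; 2 prenyl bromide (1-bromo-3-methylbut-2-ene)
Product: 3 3,5-dimethoxy-2-(3-methylbut-2-en-1-yl)phenol
Conditions: NaH, toluene, 0 °C to rt
Reagents that add atoms: none
Why: Ortho-C-alkylation of a sodium phenoxide in a non-polar solvent (the tight ion pair steers the allylic bromide to the ortho carbon, not to oxygen); the two ortho carbons of 1 are equivalent, so mono-prenylation gives one ortho isomer, which is separated from para- and O-alkylated material.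

Step 2
Reactants: 3 3,5-dimethoxy-2-(3-methylbut-2-en-1-yl)phenol; 4 (E)-4-acetoxycinnamic acid
Product: 5 3,5-dimethoxy-2-(3-methylbut-2-en-1-yl)phenyl (E)-3-(4-acetoxyphenyl)prop-2-enoate
Conditions: DCC, DMAP (cat.), CH2Cl2, 0 °C to rt
Reagents that add atoms: none
Why: Steglich esterification: DCC activates the acid and DMAP relays the acyl group to the hindered phenol, while the aryl acetate is untouched under these neutral conditions.

Step 3
Reactants: 5 3,5-dimethoxy-2-(3-methylbut-2-en-1-yl)phenyl (E)-3-(4-acetoxyphenyl)prop-2-enoate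
Product: 8 racemic 2-(4-hydroxyphenyl)-5,7-dimethoxy-8-(3-methylbut-2-en-1-yl)chroman-4-one, via chalcone acetate 6 (not isolated), via chalcone 7 (not isolated)
Conditions: hν (300 nm, Pyrex), degassed MeCN (0.005 M), rt; then 1% aq NaOH added to the photolysate, 0 °C to rt; dil. HCl to pH 6
Reagents that add atoms: none
Why: Excitation of the aryl cinnamate cleaves the ArO–CO bond homolytically; the caged acyl/phenoxyl radical pair recombines at the only free ortho carbon (the future C4a) and the dienone tautomerises to 2'-hydroxychalcone 6, which the added hydroxide deacetylates to 7 and whose phenoxide (the former ester oxygen, O1) adds to the enone β-carbon to close ring C. The closest known reaction types are the photo-Fries rearrangement of aryl cinnamates to 2'-hydroxychalcones and the base-mediated chalcone–flavanone isomerisation (oxa-Michael addition). The pyranone ring is closed in the 6-endo-trig mode. The new stereocentre C2 is formed without control, as the racemate, and is resolved in step 4. The step needs ortho- over para-migration and ring closure through the right oxygen: the prenyl group blocks the second ortho carbon, the para-acyl isomer cannot cyclise and is removed, and because the other peri oxygen is a methyl ether only O1 can close, so 8-prenyl/6-prenyl scrambling is excluded. E and Z photoisomers of 5 converge, since both give the same flavanone after the base stage.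

Step 4
Reactants: 8 racemic 2-(4-hydroxyphenyl)-5,7-dimethoxy-8-(3-methylbut-2-en-1-yl)chroman-4-one
Product: 9 (2S)-2-(4-hydroxyphenyl)-5,7-dimethoxy-8-(3-methylbut-2-en-1-yl)chroman-4-one (the unreacted enantiomer)
Conditions: Cp*RhCl[(R,R)-TsDPEN] (1 mol%), HCO2H/Et3N (5:2), EtOAc, rt, run to just past half conversion
Reagents that add atoms: none
Why: Kinetic resolution by Noyori–Ikariya asymmetric transfer hydrogenation: the (R,R) catalyst forms the 4R carbinol and can do so along the favoured axial trajectory only on the 2R ketone (giving the cis-(2R,4R)-alcohol), so the 2S ketone 9 should be left behind and is separated by chromatography; the prenyl alkene and the phenol are inert to the metal hydride.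

Step 5
Reactants: 9 (2S)-2-(4-hydroxyphenyl)-5,7-dimethoxy-8-(3-methylbut-2-en-1-yl)chroman-4-one
Product: 10 (2S)-5-hydroxy-2-(4-hydroxyphenyl)-7-methoxy-8-(3-methylbut-2-en-1-yl)chroman-4-one
Conditions: MgI2·OEt2, THF, 60 °C
Reagents that add atoms: none
Why: Chelation-assisted ether cleavage: Mg2+ bridges the C4 carbonyl and the peri C5 oxygen and iodide removes that methyl group by SN2, which should leave intact the C7 methyl ether, the prenyl group and, since ring C is not opened, the C2 configuration.

Step 6
Reactants: 10 (2S)-5-hydroxy-2-(4-hydroxyphenyl)-7-methoxy-8-(3-methylbut-2-en-1-yl)chroman-4-one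
Product: 11 (2S,4R)-2-(4-hydroxyphenyl)-7-methoxy-8-(3-methylbut-2-en-1-yl)chroman-4,5-diol (target)
Conditions: LiBH(s-Bu)3 (L-Selectride, 4 equiv), THF, −78 to −20 °C; MeOH, pH 7 phosphate buffer
Reagents that add atoms: none
Why: Diastereoselective ketone reduction under steric approach control: after deprotonation of the two phenols the bulky trialkylborohydride should attack C4 of the half-chair (2-aryl equatorial) from the equatorial side, away from the axial H-2, so that the new hydroxyl is axial and trans to the aryl group, which is the 4R configuration; the neutral work-up protects the acid-labile benzylic alcohol.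

Compound list
1 | 3,5-dimethoxyphenol | COc1cc(O)cc(OC)c1 | starting material
2 | prenyl bromide (1-bromo-3-methylbut-2-ene) | CC(C)=CCBr | starting material
3 | 3,5-dimethoxy-2-(3-methylbut-2-en-1-yl)phenol | COc1cc(O)c(CC=C(C)C)c(OC)c1 | intermediate
4 | (E)-4-acetoxycinnamic acid | CC(=O)Oc1ccc(/C=C/C(=O)O)cc1 | starting material
5 | 3,5-dimethoxy-2-(3-methylbut-2-en-1-yl)phenyl (E)-3-(4-acetoxyphenyl)prop-2-enoate | CC(=O)Oc1ccc(/C=C/C(=O)Oc2cc(OC)cc(OC)c2CC=C(C)C)cc1 | intermediate
6 | chalcone acetate: (E)-3-(4-acetoxyphenyl)-1-[2-hydroxy-4,6-dimethoxy-3-(3-methylbut-2-en-1-yl)phenyl]prop-2-en-1-one | CC(=O)Oc1ccc(/C=C/C(=O)c2c(O)c(CC=C(C)C)c(OC)cc2OC)cc1 | intermediate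
7 | chalcone: (E)-1-[2-hydroxy-4,6-dimethoxy-3-(3-methylbut-2-en-1-yl)phenyl]-3-(4-hydroxyphenyl)prop-2-en-1-one | Oc1ccc(/C=C/C(=O)c2c(O)c(CC=C(C)C)c(OC)cc2OC)cc1 | intermediate
8 | racemic 2-(4-hydroxyphenyl)-5,7-dimethoxy-8-(3-methylbut-2-en-1-yl)chroman-4-one | COc1cc(OC)c2c(c1CC=C(C)C)OC(c1ccc(O)cc1)CC2=O | intermediate
9 | (2S)-2-(4-hydroxyphenyl)-5,7-dimethoxy-8-(3-methylbut-2-en-1-yl)chroman-4-one | COc1cc(OC)c2c(c1CC=C(C)C)O[C@H](c1ccc(O)cc1)CC2=O | intermediate
10 | (2S)-5-hydroxy-2-(4-hydroxyphenyl)-7-methoxy-8-(3-methylbut-2-en-1-yl)chroman-4-one | COc1cc(O)c2c(c1CC=C(C)C)O[C@H](c1ccc(O)cc1)CC2=O | intermediate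
11 | (2S,4R)-2-(4-hydroxyphenyl)-7-methoxy-8-(3-methylbut-2-en-1-yl)chroman-4,5-diol | COc1cc(O)c2c(c1CC=C(C)C)O[C@H](c1ccc(O)cc1)C[C@H]2O | target

Total step count: 6. Longest linear sequence: 6 steps (1 → 3 → 5 → 8 → 9 → 10 → 11).

Steps most likely to fail

Step 3. The O-to-C acyl migration may be inefficient. E/Z isomerisation of the cinnamate and escape of the radical pair from the solvent cage (returning phenol 3) can outrun recombination, some acyl can migrate to the para carbon, and the chalcone formed screens the light. Fallback, from phenol 3, returning at chalcone 7: magnesium-mediated ortho-formylation (MgCl2, Et3N, paraformaldehyde, MeCN, reflux) can only go to the one free ortho carbon and should give 2-hydroxy-4,6-dimethoxy-3-(3-methylbut-2-en-1-yl)benzaldehyde F1. Addition of MeMgBr (THF, 0 °C) gives racemic 1-[2-hydroxy-4,6-dimethoxy-3-(3-methylbut-2-en-1-yl)phenyl]ethan-1-ol F2, and MnO2 (CH2Cl2) oxidises it to 1-[2-hydroxy-4,6-dimethoxy-3-(3-methylbut-2-en-1-yl)phenyl]ethan-1-one F3. Claisen–Schmidt condensation of F3 with 4-hydroxybenzaldehyde (KOH, EtOH/H2O) then gives chalcone 7, which is closed to 8 with 1% aq NaOH as in the second stage of step 3.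

Step 6. Facial selectivity of hydride delivery at C4 may be poor (axial attack gives the cis-4-ol), the chelated lithium 5-phenoxide ketone may be reduced sluggishly, and the benzylic alcohol may ionise during work-up. Fallback, from 10, returning at 11: NaBH4 (EtOH/THF, 0 °C) reduces 5-hydroxyflavanones by axial attack and should give (2S,4S)-2-(4-hydroxyphenyl)-7-methoxy-8-(3-methylbut-2-en-1-yl)chroman-4,5-diol F4. Its C4 centre is then epimerised in dilute aqueous acid (aqueous acetone, acetate buffer near pH 4, rt): the C4 cation, stabilised by O1, the 5-hydroxyl and the 7-methoxyl, is recaptured by water along the axial trajectory, and the trans epimer 11 is separated from remaining F4 by chromatography.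

Step 4. Discrimination between the enantiomers may be incomplete, because the 5-methoxy and 8-prenyl groups crowd both reacting faces and slow the fast enantiomer, so that the recovered ketone is not enantiopure. Fallback, from 8, returning at 9: NaBH4 (MeOH, 0 °C) gives racemic cis-2-(4-hydroxyphenyl)-5,7-dimethoxy-8-(3-methylbut-2-en-1-yl)chroman-4-ol F5. Lipase-catalysed acylation (lipase PS, vinyl acetate, t-BuOMe, rt) follows the usual preference of lipases for the R carbinol and should convert one enantiomer into (2R,4R)-2-(4-hydroxyphenyl)-5,7-dimethoxy-8-(3-methylbut-2-en-1-yl)chroman-4-yl acetate F6. The enantiomer left unreacted, (2S,4S)-2-(4-hydroxyphenyl)-5,7-dimethoxy-8-(3-methylbut-2-en-1-yl)chroman-4-ol F7, is separated and oxidised with MnO2 (CH2Cl2) to ketone 9.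

Further compounds
F1 | step 3 | 2-hydroxy-4,6-dimethoxy-3-(3-methylbut-2-en-1-yl)benzaldehyde | COc1cc(OC)c(C=O)c(O)c1CC=C(C)C
F2 | step 3 | racemic 1-[2-hydroxy-4,6-dimethoxy-3-(3-methylbut-2-en-1-yl)phenyl]ethan-1-ol | COc1cc(OC)c(C(C)O)c(O)c1CC=C(C)C
F3 | step 3 | 1-[2-hydroxy-4,6-dimethoxy-3-(3-methylbut-2-en-1-yl)phenyl]ethan-1-one | COc1cc(OC)c(C(C)=O)c(O)c1CC=C(C)C
F4 | step 6 | (2S,4S)-2-(4-hydroxyphenyl)-7-methoxy-8-(3-methylbut-2-en-1-yl)chroman-4,5-diol | COc1cc(O)c2c(c1CC=C(C)C)O[C@H](c1ccc(O)cc1)C[C@@H]2O
F5 | step 4 | racemic cis-2-(4-hydroxyphenyl)-5,7-dimethoxy-8-(3-methylbut-2-en-1-yl)chroman-4-ol (both enantiomers) | COc1cc(OC)c2c(c1CC=C(C)C)O[C@H](c1ccc(O)cc1)C[C@@H]2O.COc1cc(OC)c2c(c1CC=C(C)C)O[C@@H](c1ccc(O)cc1)C[C@H]2O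
F6 | step 4 | (2R,4R)-2-(4-hydroxyphenyl)-5,7-dimethoxy-8-(3-methylbut-2-en-1-yl)chroman-4-yl acetate | COc1cc(OC)c2c(c1CC=C(C)C)O[C@@H](c1ccc(O)cc1)C[C@H]2OC(C)=O
F7 | step 4 | (2S,4S)-2-(4-hydroxyphenyl)-5,7-dimethoxy-8-(3-methylbut-2-en-1-yl)chroman-4-ol | COc1cc(OC)c2c(c1CC=C(C)C)O[C@H](c1ccc(O)cc1)C[C@@H]2O
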